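Everything rests on cutting the bond between the ester carbonyl carbon (C1) and the vinylic carbon C2 of the (Z)-4-acetoxy-2-methylbut-2-enoate. The Z acid, prone to Z/E isomerisation and butenolide formation, is therefore never made or activated. The (S)-benzylic alcohol carries C1 as an O-alkyl S-phenyl thiocarbonate, and C2 arrives as a (Z)-alkenylstannane. One base-free Pd(0)/Cu(I) desulfitative coupling joins both halves with retention at C2=C3 and at the carbinol carbon. It exploits the cis relation of C1 and the C4 acetoxymethyl group across C2=C3, preset by a five-membered oxa-aluminacycle. The chelated phenol on the benzene ring, the enone and the allylic acetate stay unprotected.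

Key step: step 6

Remark: C1–C4 number the but-2-enoate chain from the ester carbonyl. Tributyltin triflate, S-phenyl chlorothioformate, copper(I) diphenylphosphinate and 2-methylprop-1-enylmagnesium bromide are taken as purchasable reagents.

Step 1
Reactants: 1 but-2-yn-1-ol
Product: 3 (Z)-3-(tributylstannyl)but-2-en-1-ol, via cyclic vinylalanate 2 (not isolated)
Conditions: Red-Al (1.3 equiv), Et2O, 0 °C to rt; then Bu3SnOTf (1.3 equiv), −78 °C to rt; aq. Rochelle salt
Reagents that add atoms: tributyltin trifluoromethanesulfonate, CCCC[Sn](CCCC)(CCCC)OS(=O)(=O)C(F)(F)F; Red-Al, [Na+].[H][Al-]([H])(OCCOC)OCCOC (its non-hydrogen atoms stay only in 2)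
Why: Alkoxide-directed trans-hydroalumination of a propargylic alcohol puts aluminium on C3 within the five-membered ring of 2, and Al-to-Sn exchange at the sp2 carbon (electrophilic substitution with retention, driven by Al–O bond formation) should therefore leave tin cis to CH2OH, which is the Z geometry needed later.

Step 2
Reactants: 3 (Z)-3-(tributylstannyl)but-2-en-1-ol
Product: 4 (Z)-3-(tributylstannyl)but-2-en-1-yl acetate
Conditions: Ac2O, Et3N, DMAP (cat.), CH2Cl2, 0 °C
Reagents that add atoms: acetic anhydride, CC(=O)OC(C)=O
Why: DMAP-catalysed O-acetylation (nucleophilic acyl substitution) of the primary allylic alcohol leaves the C–Sn bond and the alkene geometry untouched and caps the oxygen that would otherwise lactonise onto the cis ester after the coupling.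

Step 3
Reactants: 5 methyl 5-acetyl-2-hydroxybenzoate
Product: 6 methyl 2-hydroxy-5-[(1S)-1-hydroxyethyl]benzoate
Conditions: RuCl[(S,S)-TsDPEN](p-cymene) (0.5 mol%), HCO2H/Et3N 5:2, 30 °C
Reagents that add atoms: none
Why: Noyori asymmetric transfer hydrogenation: the (S,S)-TsDPEN–Ru hydride, oriented by the CH/π contact between its arene ligand and the aryl ring of 5, delivers hydride to the Re face of the aryl methyl ketone and so sets the S carbinol centre, while the ester and the phenol are inert.

Step 4
Reactants: 6 methyl 2-hydroxy-5-[(1S)-1-hydroxyethyl]benzoate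
Product: 8 1-{2-hydroxy-5-[(1S)-1-hydroxyethyl]phenyl}-3-methylbut-2-en-1-one, via Weinreb amide 7 (not isolated)
Conditions: MeNH(OMe)·HCl (1.3 equiv), iPrMgCl (4.6 equiv), THF, −20 to 0 °C; then 2-methylprop-1-enylmagnesium bromide (2.5 equiv), 0 °C to rt; inverse quench into cold aq. NH4Cl/citric acid
Reagents that add atoms: 2-methylprop-1-enylmagnesium bromide, CC(C)=C[Mg]Br; N,O-dimethylhydroxylamine hydrochloride, CNOC.Cl (its atoms stay only in 7)
Why: Weinreb ketone synthesis run in one pot: the magnesium amide turns the ester into the N-methoxy-N-methylamide, whose chelated tetrahedral adduct with the alkenyl Grignard reagent resists a second addition until the cold, mildly acidic quench, and the carbinol centre, present only as its alkoxide, is not touched.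

Step 5
Reactants: 8 1-{2-hydroxy-5-[(1S)-1-hydroxyethyl]phenyl}-3-methylbut-2-en-1-one
Product: 9 O-{(1S)-1-[4-hydroxy-3-(3-methylbut-2-enoyl)phenyl]ethyl} S-phenyl thiocarbonate
Conditions: PhSC(O)Cl (1.05 equiv), pyridine (1.5 equiv), CH2Cl2, −30 to 0 °C
Reagents that add atoms: S-phenyl chlorothioformate, O=C(Cl)Sc1ccccc1
Why: Pyridine-mediated O-acylation with a chlorothioformate should pick the free secondary hydroxyl over the phenol, whose O–H is locked in a six-membered hydrogen-bond chelate to the enone carbonyl, and keeps the S centre because the benzylic C–O bond is not broken.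

Step 6
Reactants: 9 O-{(1S)-1-[4-hydroxy-3-(3-methylbut-2-enoyl)phenyl]ethyl} S-phenyl thiocarbonate; 4 (Z)-3-(tributylstannyl)but-2-en-1-yl acetate
Product: 10 (1S)-1-[4-hydroxy-3-(3-methylbut-2-enoyl)phenyl]ethyl (2Z)-4-(acetyloxy)-2-methylbut-2-enoate (target)
Conditions: Pd2(dba)3 (2.5 mol%), P(2-furyl)3 (20 mol%), copper(I) diphenylphosphinate (1.3 equiv), degassed THF, 25 to 45 °C
Reagents that add atoms: none
Why: Proposed new method: Pd(0) should insert into the C(acyl)–S bond of 9 (an insertion known for O-alkyl S-aryl thiocarbonates in the Pd-catalysed thioesterification of alkynes) to give an alkoxycarbonyl–Pd–SPh complex; Cu(I) then binds the thiolate while its phosphinate takes up tin, the alkenyl group of 4 moves to Pd with retention, and reductive elimination forms the C1–C2 bond. The closest known reaction types are the Liebeskind–Srogl ketone synthesis from thiol esters and organostannanes under Pd(0)/copper(I) diphenylphosphinate and the Stille coupling of vinylstannanes with chloroformates; only the thiocarbonate as acyl partner is new, chosen because the chloroformate of a 4-hydroxybenzylic alcohol would ionise with loss of CO2, whereas 4-alkoxybenzyl thiocarbonates are storable reagents. No ring is closed and no stereocentre is created: the Z geometry of C2=C3 is carried over from 4, and the S centre persists because its C–O bond is never broken. The step needs C–S insertion to outrun Pd(0) ionisation of the allylic acetates in 4 and 10 and of the benzylic C–O bond, which the weakly donating tri(2-furyl)phosphine, the thiophilic copper salt and the mild temperature should secure. Because no base is present and diphenylphosphinate is far too weak a base for the chelated phenol, three side paths stay closed: 1,6-elimination to a quinone methide, oxa-Michael closure to the 2,2-dimethylchromanone, and Z-to-E isomerisation through an activated acyl derivative of the acid.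

Compound list
1 | but-2-yn-1-ol | CC#CCO | starting material
2 | sodium 2,2-bis(2-methoxyethoxy)-3-methyl-2,5-dihydro-1,2-oxaaluminol-2-uide (cyclic vinylalanate) | [Na+].CC1=CCO[Al-]1(OCCOC)OCCOC | intermediate
3 | (Z)-3-(tributylstannyl)but-2-en-1-ol | OC/C=C(/C)[Sn](CCCC)(CCCC)CCCC | intermediate
4 | (Z)-3-(tributylstannyl)but-2-en-1-yl acetate | CC(=O)OC/C=C(/C)[Sn](CCCC)(CCCC)CCCC | intermediate
5 | methyl 5-acetyl-2-hydroxybenzoate | COC(=O)c1cc(C(C)=O)ccc1O | starting material
6 | methyl 2-hydroxy-5-[(1S)-1-hydroxyethyl]benzoate | C[C@H](O)c1ccc(O)c(C(=O)OC)c1 | intermediate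
7 | 2-hydroxy-5-[(1S)-1-hydroxyethyl]-N-methoxy-N-methylbenzamide (present as its magnesium salt) | C[C@H](O)c1ccc(O)c(C(=O)N(C)OC)c1 | intermediate
8 | 1-{2-hydroxy-5-[(1S)-1-hydroxyethyl]phenyl}-3-methylbut-2-en-1-one | C[C@H](O)c1ccc(O)c(C(=O)C=C(C)C)c1 | intermediate
9 | O-{(1S)-1-[4-hydroxy-3-(3-methylbut-2-enoyl)phenyl]ethyl} S-phenyl thiocarbonate | O=C(Sc1ccccc1)O[C@@H](C)c1ccc(O)c(C(=O)C=C(C)C)c1 | intermediate
10 | (1S)-1-[4-hydroxy-3-(3-methylbut-2-enoyl)phenyl]ethyl (2Z)-4-(acetyloxy)-2-methylbut-2-enoate | CC(=O)OC/C=C(/C)C(=O)O[C@@H](C)c1ccc(O)c(C(=O)C=C(C)C)c1 | target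

Total step count: 6. Longest linear sequence: 4 steps (5 → 6 → 8 → 9 → 10; the stannane branch 1 → 3 → 4 joins at step 6).

Steps most likely to fail

Step 6 (Proposed new method). Insertion of Pd(0) into the C–S bond of a thiocarbonate may be too slow at a temperature that the substrate tolerates. Ionisation of the allylic acetate or of the benzylic C–O bond by Pd(0), or protodestannylation, could then take over. The fallback uses known chemistry, sets out from 4 and 8, and comes back at 10. Iododestannylation of 4 (I2, CH2Cl2, 0 °C, retention) should give (Z)-3-iodobut-2-en-1-yl acetate F1. A Pd-catalysed three-component alkoxycarbonylation of F1 with carbon monoxide (1 atm) and alcohol 8 (PdCl2(PPh3)2, iPr2NEt, THF, 45 °C) then forms the same C1–C2 bond by CO insertion into the (Z)-alkenyl–Pd bond. The secondary hydroxyl of 8 captures the acyl–Pd species.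

Step 5. Chemoselection may erode through competing acylation at the phenolic oxygen, or the base may induce oxa-Michael ring closure. The fallback sets out from 8 and comes back at 9. It replaces kinetic selection by acylating both oxygens and letting their different lability sort them out. Excess 1,1'-carbonyldiimidazole (CH2Cl2, rt) should give the bis(imidazole-1-carboxylate) F2. Brief stirring with wet THF hydrolyses only the activated aryl imidazolecarboxylate and leaves (1S)-1-[4-hydroxy-3-(3-methylbut-2-enoyl)phenyl]ethyl imidazole-1-carboxylate F3. Azolide thiolysis of F3 with thiophenol (cat. Et3N, CH2Cl2, rt) then delivers 9.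

Step 4. Amide formation may be sluggish at an ester deactivated by the neighbouring magnesium phenoxide, so that the Grignard reagents attack unreacted ester and add twice. The fallback sets out from 6 and comes back at 8. Saponification (LiOH, THF/H2O) should give 2-hydroxy-5-[(1S)-1-hydroxyethyl]benzoic acid F4. Its trilithium salt is treated with further 2-methylprop-1-enyllithium (made from 1-bromo-2-methylprop-1-ene and t-BuLi; at least 4 equiv in all, THF, −78 to 0 °C). This is the carboxylate–organolithium ketone synthesis, in which the geminal dilithium diolate blocks over-addition until the inverse quench into cold aq. NH4Cl.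

Further compounds
F1 | step 6 | (Z)-3-iodobut-2-en-1-yl acetate | CC(=O)OC/C=C(/C)I
F2 | step 5 | (1S)-1-{4-[(imidazol-1-ylcarbonyl)oxy]-3-(3-methylbut-2-enoyl)phenyl}ethyl imidazole-1-carboxylate | O=C(O[C@@H](C)c1ccc(OC(=O)n2ccnc2)c(C(=O)C=C(C)C)c1)n1ccnc1
F3 | step 5 | (1S)-1-[4-hydroxy-3-(3-methylbut-2-enoyl)phenyl]ethyl imidazole-1-carboxylate | O=C(O[C@@H](C)c1ccc(O)c(C(=O)C=C(C)C)c1)n1ccnc1
F4 | step 4 | 2-hydroxy-5-[(1S)-1-hydroxyethyl]benzoic acid | C[C@H](O)c1ccc(O)c(C(=O)O)c1
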